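**Retrosynthetic overview**
1. Numbering follows the 2,3-dihydro-1-benzofuran-4,6-dione core: ring A is the carbocycle (C3a, C4, C5, C6, C7, C7a) and ring B the dihydrofuran (O1, C2, C3, C3a, C7a). The strategy rests on C5: with its two prenyl groups and the flanking C4 and C6 carbonyls it is a diprenylmalonyl unit, while C3a–C7a–C7 is the α'-carbon, carbonyl carbon and α-carbon of an isobutyryl β-diketone already held in ring B.
2. Key disconnection: C3a–C4 and C6–C7, a [3+3] double C-acylation of a ring B 2-alkoxy-4-silyloxydiene by 2,2-diprenylmalonyl dichloride (Effenberger-type), so no phloroglucinol is made at any stage.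
3. The diene goes back through a 2-(acylmethylidene)tetrahydrofuran to a δ-hydroxy β-diketone, cut at C3–C3a into the dianion of 5-methylhexane-2,4-dione and an (R)-epoxide from methyl (R)-glycerate acetonide. The dichloride comes from dimethyl malonate and prenyl bromide.
4. Ring order: ring B first (cyclodehydration), ring A last (key step), then removal of the silyl ether. The single stereocentre C2 comes from the chiral pool and no bond to it is broken.

Key step: step 11

Assumption: the exocyclic enol drawn in the target (OH hydrogen-bonded to the C6 carbonyl) is one tautomer of a rapidly equilibrating acyl-trione, so its geometry is not set by any step and should settle thermodynamically.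

**Step 1**
Reactants: 1 methyl (R)-2,2-dimethyl-1,3-dioxolane-4-carboxylate
Product: 2 (R)-2-(2,2-dimethyl-1,3-dioxolan-4-yl)propan-2-ol
Conditions: MeMgBr (3.0 equiv), THF, 0 °C → 23 °C; aq. NH4Cl
Reagents that add atoms: methylmagnesium bromide, C[Mg]Br
Why: Double Grignard addition to the ester gives the tertiary carbinol, and the acetal-protected stereocentre should be carried through because the intermediate ketone is consumed faster than it is enolised.

**Step 2**
Reactants: 2 (R)-2-(2,2-dimethyl-1,3-dioxolan-4-yl)propan-2-ol
Product: 3 (R)-3-methylbutane-1,2,3-triol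
Conditions: Dowex 50WX8 (H+ form), THF/H2O, 50 °C; filtration, evaporation
Reagents that add atoms: none
Why: Acid-catalysed acetal hydrolysis with a resin that is filtered off frees the 1,2-diol without breaking a bond to the stereocentre.

**Step 3**
Reactants: 3 (R)-3-methylbutane-1,2,3-triol
Product: 4 (R)-2,3-dihydroxy-3-methylbutyl 4-methylbenzenesulfonate
Conditions: TsCl (1.05 equiv), Bu2SnO (2 mol %), Et3N (1.2 equiv), CH2Cl2/MeCN, 0 °C → 23 °C
Reagents that add atoms: p-toluenesulfonyl chloride, Cc1ccc(S(=O)(=O)Cl)cc1
Why: Stannylene-mediated regioselective sulfonylation of a 1,2-diol should activate only the primary hydroxyl, the secondary and tertiary hydroxyls being far less reactive.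

**Step 4**
Reactants: 4 (R)-2,3-dihydroxy-3-methylbutyl 4-methylbenzenesulfonate
Product: 6 triethyl({2-[(2R)-oxiran-2-yl]propan-2-yl}oxy)silane, via (R)-2-(oxiran-2-yl)propan-2-ol 5 (not isolated)
Conditions: DBU (1.2 equiv), CH2Cl2, 0 °C → 23 °C; then 2,6-lutidine (3 equiv), Et3SiOTf (1.5 equiv), −78 °C → −40 °C; aq. NaHCO3
Reagents that add atoms: triethylsilyl trifluoromethanesulfonate, CC[Si](CC)(CC)OS(=O)(=O)C(F)(F)F
Why: Intramolecular Williamson closure (3-exo-tet) by the secondary hydroxyl at the primary carbon leaves the stereocentre untouched, the amidine base in an aprotic medium should not form the tertiary alkoxide needed for a Payne rearrangement, and silylation of the volatile epoxy alcohol in the same flask caps the tertiary hydroxyl at low temperature without opening the epoxide.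

**Step 5**
Reactants: 6 triethyl({2-[(2R)-oxiran-2-yl]propan-2-yl}oxy)silane, 7 5-methylhexane-2,4-dione
Product: 8 (R)-8-hydroxy-2,9-dimethyl-9-[(triethylsilyl)oxy]decane-3,5-dione
Conditions: 7 (1.5 equiv), LiN(i-Pr)2 (3.1 equiv), THF, 0 °C; −78 °C, 6 (1.0 equiv), then BF3·OEt2 (1.2 equiv), −78 °C, 1 h; aq. NH4Cl at −78 °C
Reagents that add atoms: none
Why: The 1,3-diketone dianion, formed at the methyl terminus and not at the isopropyl methine, should open the BF3-activated epoxide by SN2 attack at its CH2 so that the carbinol stereocentre is not involved, and the boron-bound alkoxide at −78 °C should not start a 1,2-silyl shift from the neighbouring tertiary oxygen.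

**Step 6**
Reactants: 8 (R)-8-hydroxy-2,9-dimethyl-9-[(triethylsilyl)oxy]decane-3,5-dione
Product: 9 (E)-3-methyl-1-[(5R)-5-{2-[(triethylsilyl)oxy]propan-2-yl}dihydrofuran-2(3H)-ylidene]butan-2-one
Conditions: PPTS (0.1 equiv), 4 Å molecular sieves, CH2Cl2, 23 °C → 40 °C
Reagents that add atoms: none
Why: 5-exo-trig hemiketalisation of the δ-hydroxyl onto the nearer carbonyl and dehydration toward the doubly activated methylene should give the conjugated vinylogous ester (ring B closed; either alkene geometry serves the next step), and the mild anhydrous acid should spare the hindered tertiary silyl ether.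

**Step 7**
Reactants: 9 (E)-3-methyl-1-[(5R)-5-{2-[(triethylsilyl)oxy]propan-2-yl}dihydrofuran-2(3H)-ylidene]butan-2-one
Product: 10 triethyl{[2-((2R)-5-{(1Z)-3-methyl-2-[(trimethylsilyl)oxy]but-1-en-1-yl}-2,3-dihydrofuran-2-yl)propan-2-yl]oxy}silane
Conditions: Me3SiOTf (1.3 equiv), Et3N (2.0 equiv), Et2O, 0 °C → 23 °C; pentane, filtration under argon, evaporation; used crude
Reagents that add atoms: trimethylsilyl trifluoromethanesulfonate, C[Si](C)(C)OS(=O)(=O)C(F)(F)F
Why: Soft enolisation, in which O-silylation of the vinylogous ester gives a 1-silyloxy-3-alkoxyallyl cation that the amine should deprotonate at the ring CH2 (γ) in preference to the hindered isopropyl methine, gives the linearly conjugated endocyclic diene, the same γ-enolisation by which other vinylogous esters are turned into silyloxydienes.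

**Step 8**
Reactants: 11 dimethyl malonate, 12 prenyl bromide (1-bromo-3-methylbut-2-ene)
Product: 13 dimethyl 2,2-bis(3-methylbut-2-en-1-yl)malonate
Conditions: NaH (2.3 equiv), 12 (2.3 equiv), THF/DMF, 0 °C → 23 °C
Reagents that add atoms: none
Why: Double malonic ester alkylation, in which the soft malonate anion attacks prenyl bromide at its primary carbon without allylic transposition.

**Step 9**
Reactants: 13 dimethyl 2,2-bis(3-methylbut-2-en-1-yl)malonate
Product: 14 2,2-bis(3-methylbut-2-en-1-yl)malonic acid
Conditions: KOH (6 equiv), EtOH/H2O, 80 °C; then 1 M aq. KHSO4 to pH 2 at 0 °C, EtOAc extraction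
Reagents that add atoms: potassium hydroxide, [K+].[OH-]
Why: Saponification of the hindered diester proceeds through the stable dicarboxylate, and cold acidification with hydrogen sulfate should give the diacid without decarboxylation or addition of acid to the prenyl double bonds.

**Step 10**
Reactants: 14 2,2-bis(3-methylbut-2-en-1-yl)malonic acid
Product: 16 2,2-bis(3-methylbut-2-en-1-yl)malonyl dichloride, via disodium 2,2-bis(3-methylbut-2-en-1-yl)malonate 15 (not isolated)
Conditions: NaH (2.0 equiv), THF, 0 °C → 23 °C; then (COCl)2 (2.2 equiv), DMF (cat.), 0 °C → 23 °C; evaporation, hexane, filtration under argon; used crude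
Reagents that add atoms: oxalyl chloride, ClC(=O)C(=O)Cl
Why: Acid chloride formation from the carboxylate salt with oxalyl chloride under Vilsmeier-type catalysis releases only CO, CO2 and NaCl, so no HCl is present to add to the prenyl groups.

**Step 11**
Reactants: 10 triethyl{[2-((2R)-5-{(1Z)-3-methyl-2-[(trimethylsilyl)oxy]but-1-en-1-yl}-2,3-dihydrofuran-2-yl)propan-2-yl]oxy}silane, 16 2,2-bis(3-methylbut-2-en-1-yl)malonyl dichloride
Product: 18 O-triethylsilyl garcinielliptone HC [(2R)-7-(1-hydroxy-2-methylpropylidene)-5,5-bis(3-methylbut-2-en-1-yl)-2-{2-[(triethylsilyl)oxy]propan-2-yl}-2,3-dihydro-1-benzofuran-4,6(5H,7H)-dione], via mono-C-acylated acid chloride 17 (not isolated)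
Conditions: 16 (1.2 equiv), 2,6-di-tert-butyl-4-methylpyridine (3 equiv), CH2Cl2, 0 °C; 10 added by syringe pump over 8 h (final 0.005 M); then 23 °C, 12 h; pH 4 phosphate buffer work-up
Reagents that add atoms: none
Why: Proposed new method: the terminal ring carbon of the silyloxydiene (the future C3a, vinylogous to the silyloxy group) should attack one acid chloride to give an allyl cation stabilised by the ring oxygen and the silyloxy group, chloride removes the silyl group as Me3SiCl, and the vinylogous ester 17 so formed then attacks the second acid chloride through its α-carbon (the future C7) while the hindered pyridine takes up the HCl, after which enolisation gives the hydrogen-bonded acyl-trione as a thermodynamic sink. The closest known reactions are the Effenberger annulation of silyl enol ethers with malonyl dichlorides to cyclic β-triketones and the [3+3] cyclisations of 1,3-bis(silyloxy)dienes with 1,3-dielectrophiles, but the combination of a cyclic 2-alkoxy-4-silyloxydiene with a 2,2-disubstituted malonyl dichloride is without direct example. Ring A is closed by a 6-exo-trig attack of C7 on the second acyl chloride carbon, which forms C6–C7 after C3a–C4. No stereocentre is created, and the C2 centre is remote from both bond-forming sites and is not enolisable. The step needs C- over O-acylation and ring closure over chain growth: the dichloride has no α-hydrogen, so ketene and pyranone pathways are closed, O-acylation through the isobutyryl oxygen would need an eight-membered ring, and because the dichloride is symmetric a first attack through C7 in place of C3a would lead to the same product. Slow addition of the diene at high dilution should keep intermolecular acylation of 17 below the rate of ring closure, which the quaternary C5 centre accelerates.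

**Step 12**
Reactants: 18 O-triethylsilyl garcinielliptone HC
Product: 19 garcinielliptone HC
Conditions: HF·pyridine, pyridine, THF, 0 °C → 23 °C; pH 4 buffer work-up
Reagents that add atoms: none
Why: Fluoride-mediated cleavage of the tertiary silyl ether under pyridine-buffered conditions should leave the acidic acyl-trione, the prenyl groups and the C2 stereocentre untouched.

**Compound list**
1 | methyl (R)-2,2-dimethyl-1,3-dioxolane-4-carboxylate | COC(=O)[C@H]1COC(C)(C)O1 | starting material
2 | (R)-2-(2,2-dimethyl-1,3-dioxolan-4-yl)propan-2-ol | CC(C)(O)[C@H]1COC(C)(C)O1 | intermediate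
3 | (R)-3-methylbutane-1,2,3-triol | CC(C)(O)[C@H](O)CO | intermediate
4 | (R)-2,3-dihydroxy-3-methylbutyl 4-methylbenzenesulfonate | CC(C)(O)[C@H](O)COS(=O)(=O)c1ccc(C)cc1 | intermediate
5 | (R)-2-(oxiran-2-yl)propan-2-ol | CC(C)(O)[C@H]1CO1 | intermediate (not isolated)
6 | triethyl({2-[(2R)-oxiran-2-yl]propan-2-yl}oxy)silane | CC(C)(O[Si](CC)(CC)CC)[C@H]1CO1 | intermediate
7 | 5-methylhexane-2,4-dione | CC(=O)CC(=O)C(C)C | starting material
8 | (R)-8-hydroxy-2,9-dimethyl-9-[(triethylsilyl)oxy]decane-3,5-dione | CC(C)C(=O)CC(=O)CC[C@@H](O)C(C)(C)O[Si](CC)(CC)CC | intermediate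
9 | (E)-3-methyl-1-[(5R)-5-{2-[(triethylsilyl)oxy]propan-2-yl}dihydrofuran-2(3H)-ylidene]butan-2-one | CC(C)C(=O)/C=C1\CC[C@H](C(C)(C)O[Si](CC)(CC)CC)O1 | intermediate
10 | triethyl{[2-((2R)-5-{(1Z)-3-methyl-2-[(trimethylsilyl)oxy]but-1-en-1-yl}-2,3-dihydrofuran-2-yl)propan-2-yl]oxy}silane | CC(C)/C(O[Si](C)(C)C)=C/C1=CC[C@H](C(C)(C)O[Si](CC)(CC)CC)O1 | intermediate
11 | dimethyl malonate | COC(=O)CC(=O)OC | starting material
12 | prenyl bromide (1-bromo-3-methylbut-2-ene) | CC(C)=CCBr | starting material
13 | dimethyl 2,2-bis(3-methylbut-2-en-1-yl)malonate | COC(=O)C(CC=C(C)C)(CC=C(C)C)C(=O)OC | intermediate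
14 | 2,2-bis(3-methylbut-2-en-1-yl)malonic acid | CC(C)=CCC(CC=C(C)C)(C(=O)O)C(=O)O | intermediate
15 | disodium 2,2-bis(3-methylbut-2-en-1-yl)malonate | CC(C)=CCC(CC=C(C)C)(C(=O)[O-])C(=O)[O-].[Na+].[Na+] | intermediate (not isolated)
16 | 2,2-bis(3-methylbut-2-en-1-yl)malonyl dichloride | CC(C)=CCC(CC=C(C)C)(C(Cl)=O)C(Cl)=O | intermediate
17 | mono-C-acylated acid chloride, 5-methyl-2-(3-methylbut-2-en-1-yl)-2-({(5R)-2-(3-methyl-2-oxobutyl)-5-{2-[(triethylsilyl)oxy]propan-2-yl}-4,5-dihydrofuran-3-yl}carbonyl)hex-4-enoyl chloride (drawn as its conjugated tautomer) | CC(C)C(=O)CC1=C(C(=O)C(CC=C(C)C)(CC=C(C)C)C(Cl)=O)C[C@H](C(C)(C)O[Si](CC)(CC)CC)O1 | intermediate (not isolated)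
18 | O-triethylsilyl garcinielliptone HC, (2R)-7-(1-hydroxy-2-methylpropylidene)-5,5-bis(3-methylbut-2-en-1-yl)-2-{2-[(triethylsilyl)oxy]propan-2-yl}-2,3-dihydro-1-benzofuran-4,6(5H,7H)-dione | CC(C)=CCC1(CC=C(C)C)C(=O)C2=C(O[C@@H](C(C)(C)O[Si](CC)(CC)CC)C2)/C(=C(/O)C(C)C)C1=O | intermediate
19 | garcinielliptone HC, (2R,7Z)-7-(1-hydroxy-2-methylpropylidene)-2-(2-hydroxypropan-2-yl)-5,5-bis(3-methylbut-2-en-1-yl)-2,3-dihydro-1-benzofuran-4,6(5H,7H)-dione | CC(C)=CCC1(CC=C(C)C)C(=O)C2=C(O[C@@H](C(C)(C)O)C2)/C(=C(/O)C(C)C)C1=O | target

**Step count**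
Total: 12 steps. Longest linear sequence: 9 steps (steps 1 to 7, then 11 and 12); the dichloride branch (steps 8 to 10) is convergent.

**Steps most likely to fail**

Step 11 (proposed new method). The ring closure may lose to chain growth, a second diene molecule acylating 17 to give open-chain bis-adducts. The second acylation may also stall, so that the remaining acid chloride is hydrolysed on work-up, or the acidic product may be O-acylated by excess dichloride. The fallback sets out from 13 and 10 and comes back to the route at 18, making the two C–C bonds one at a time by known reactions. One ester of 13 is saponified (KOH, 1.0 equiv, MeOH, 23 °C) to 3-methoxy-3-oxo-2,2-bis(3-methylbut-2-en-1-yl)propanoic acid F1. Its sodium salt with oxalyl chloride should give methyl 2-(chlorocarbonyl)-5-methyl-2-(3-methylbut-2-en-1-yl)hex-4-enoate F2. Terminal C-acylation of 10 with F2 (CH2Cl2, −78 °C → 23 °C, hindered pyridine), the known behaviour of 2,4-dioxygenated silyloxydienes toward acid chlorides, should give methyl 5-methyl-2-(3-methylbut-2-en-1-yl)-2-({(5R)-2-(3-methyl-2-oxobutyl)-5-{2-[(triethylsilyl)oxy]propan-2-yl}-4,5-dihydrofuran-3-yl}carbonyl)hex-4-enoate F3. A Dieckmann condensation (LiN(SiMe3)2, THF, 0 °C → 23 °C) through the methylene between the isobutyryl group and ring B should then close ring A, driven by formation of the stabilised trione enolate, and give 18.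

Step 7. Deprotonation at the isopropyl methine may compete with γ-deprotonation, giving the cross-positioned diene, and the diene may hydrolyse back to 9 on handling. The fallback sets out from 9 and 13 and comes back to the route at 18 without any silyl diene. 9 and 13 are condensed under equilibrating conditions (NaH, 3 equiv, MeOH cat., THF, 60 °C) in a crossed Claisen condensation at the γ-carbon, followed in the same flask by Dieckmann closure. The mono-condensation product, the keto ester F3 of the fallback to step 11, is not isolated here. The extended γ-dienolate is the thermodynamic enolate of a vinylogous ester, and only the pathway through the γ- and α-carbons ends in an enolisable trione whose enolate drives the equilibria, so deprotonation at the methine should be unproductive and reversible.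

Step 5. The epoxide, flanked by a fully substituted carbon, may open slowly, so that proton transfer quenches the dianion, or the silyl group may migrate from the tertiary to the new secondary oxygen if a free alkoxide forms. The fallback sets out from 6 and 11 and comes back to the route at 8, using a soft nucleophile and trapping the alkoxide by lactonisation. Sodio dimethyl malonate (NaOMe, MeOH, 65 °C) opens 6 at its CH2 and the alkoxide lactonises at once to methyl (5R)-2-oxo-5-{2-[(triethylsilyl)oxy]propan-2-yl}tetrahydrofuran-3-carboxylate F4. Krapcho demethoxycarbonylation (LiCl, wet DMSO, 140 °C) should give (R)-5-{2-[(triethylsilyl)oxy]propan-2-yl}dihydrofuran-2(3H)-one F5. The kinetic lithium enolate of 3-methylbutan-2-one (LiN(i-Pr)2, 2.2 equiv, THF, −78 °C) is then acylated by F5 in a Claisen-type addition to the lactone, and the hemiketal obtained on cold work-up is the ring form of 8.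

**Further compounds**
F1 | step 11 | 3-methoxy-3-oxo-2,2-bis(3-methylbut-2-en-1-yl)propanoic acid | COC(=O)C(CC=C(C)C)(CC=C(C)C)C(=O)O
F2 | step 11 | methyl 2-(chlorocarbonyl)-5-methyl-2-(3-methylbut-2-en-1-yl)hex-4-enoate | COC(=O)C(CC=C(C)C)(CC=C(C)C)C(Cl)=O
F3 | step 11 | methyl 5-methyl-2-(3-methylbut-2-en-1-yl)-2-({(5R)-2-(3-methyl-2-oxobutyl)-5-{2-[(triethylsilyl)oxy]propan-2-yl}-4,5-dihydrofuran-3-yl}carbonyl)hex-4-enoate | CC(C)C(=O)CC1=C(C(=O)C(CC=C(C)C)(CC=C(C)C)C(=O)OC)C[C@H](C(C)(C)O[Si](CC)(CC)CC)O1
F0 | step 7 | none | none
F4 | step 5 | methyl (5R)-2-oxo-5-{2-[(triethylsilyl)oxy]propan-2-yl}tetrahydrofuran-3-carboxylate | COC(=O)C1C[C@H](C(C)(C)O[Si](CC)(CC)CC)OC1=O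
F5 | step 5 | (R)-5-{2-[(triethylsilyl)oxy]propan-2-yl}dihydrofuran-2(3H)-one | O=C1CC[C@H](C(C)(C)O[Si](CC)(CC)CC)O1
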